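**Plan**
- Retrosynthetic cuts: (a) the lactone Cα–CH2 bond to ring C (enolate benzylation); (b) the ring B C5–CH2 bond next to lactone Cβ (aryl-copper opening of a cyclopropane-fused lactone); (c) the dihydrobenzofuran C2–C3 bond (carbenoid C–H insertion); (d) the bond between the ring C-bearing carbon and the ring D carbinol carbon (anti aldol).
- Enabling feature: in the dihydrobenzofuran, C2 is a benzylic carbon bonded to O1 and ring A, and C3 carries a one-carbon oxygenated substituent and is bonded to ring B (C3a). C2–C3 therefore maps onto insertion of a ring B aryl(ester)carbenoid into a C–H bond of the ArA–CH2–O ether, closing the O1–C2–C3–C3a–C7a ring.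
- Forward order: one homologated arylacetic acid 5 (from 1) feeds both halves, and silylated vanillin 7 serves as ring A (after reduction) and as ring D (as the aldehyde). Ring B branch: phenol ester, Mitsunobu ether, diazo ester 12, dihydrofuran ring (step 9), opening of bicyclic lactone 19 (lactone ring brought in intact), decarboxylation.
- Ring C branch: imide, anti aldol with 7, diol, benzylic bromide 35. The halves are joined by lactone enolate alkylation and all silyl groups leave in one fluoride step.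
- Stereochemistry: C2 from the chiral dirhodium carboxylate; C3 by base equilibration to trans; lactone Cβ from (R)-epichlorohydrin; lactone Cα by alkylation anti to the Cβ substituent; both diol carbons from the (S)-4-benzyloxazolidinone in a magnesium-catalysed anti aldol.

Key step: step 9

Remark on step 9: Rh2(R-PTTL)4 (dirhodium tetrakis[N-phthaloyl-(R)-tert-leucinate], made like the (S)-form by ligand exchange on Rh2(OAc)4) is specified for (2S) by analogy with simpler 2-(benzyloxy)aryl diazoacetates, where the (S)-tert-leucinate series is taken to give (2R); if the sense proves opposite, the antipodal catalyst is used with nothing else changed.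
Remark on step 16: the aldol is taken to run through the chelated Z-enolate with attack anti to the auxiliary benzyl group, which requires the (S)-auxiliary; if the sense proves opposite, the (R)-auxiliary is used.
Abbreviations: TBS = tert-butyldimethylsilyl, TIPS = triisopropylsilyl (TBSO, TIPSO = the silyloxy groups).

Step 1
Reactants: 1 5-bromo-2-hydroxy-3-methoxybenzaldehyde
Product: 2 5-bromo-2-(TBSO)-3-methoxybenzaldehyde
Conditions: t-BuMe2SiCl, imidazole, DMF, rt
Reagents that add atoms: tert-butyldimethylsilyl chloride, CC(C)(C)[Si](C)(C)Cl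
Why: Imidazole-promoted O-silylation masks the phenol before ylide chemistry and installs what later serves as the ring C phenol protecting group; a doubly ortho-substituted aryl silyl ether should tolerate the base and dilute acid that follow.

Step 2
Reactants: 2 5-bromo-2-(TBSO)-3-methoxybenzaldehyde
Product: 3 tert-butyl[4-bromo-2-methoxy-6-(2-methoxyethenyl)phenoxy]dimethylsilane (E/Z mixture)
Conditions: Ph3P(CH2OMe)Cl, KOt-Bu, THF, 0 °C → rt
Reagents that add atoms: (methoxymethyl)triphenylphosphonium chloride, COC[P+](c1ccccc1)(c1ccccc1)c1ccccc1.[Cl-]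
Why: Wittig methoxymethylenation of a non-enolisable aryl aldehyde adds the one carbon needed for the arylacetic acid; the alkene geometry is irrelevant because both isomers hydrolyse to the same aldehyde.

Step 3
Reactants: 3 tert-butyl[4-bromo-2-methoxy-6-(2-methoxyethenyl)phenoxy]dimethylsilane
Product: 5 [5-bromo-2-(TBSO)-3-methoxyphenyl]acetic acid, via arylacetaldehyde 4 (not isolated)
Conditions: 2 M HCl, THF, 40 °C; then Na2HPO4 (to pH 4), t-BuOH, 2-methyl-2-butene, NaH2PO4, NaClO2, 0 °C → rt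
Reagents that add atoms: water, O; sodium chlorite, [Na+].[O-]Cl=O
Why: Acid-catalysed enol ether hydrolysis and Pinnick oxidation in the same flask oxidise the arylacetaldehyde (HOCl scavenged by 2-methyl-2-butene) before it can self-condense; the hindered aryl silyl ether should withstand the dilute acid, which matters because a free phenol would close onto the aldehyde to a benzofuran.

Step 4
Reactants: 6 vanillin
Product: 7 3-methoxy-4-(TIPSO)benzaldehyde
Conditions: i-Pr3SiCl, imidazole, DMF, rt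
Reagents that add atoms: triisopropylsilyl chloride, CC(C)[Si](Cl)(C(C)C)C(C)C
Why: Imidazole-promoted silylation of the phenol gives a base-robust aryl TIPS ether that is used twice, as the ring A precursor and as the ring D aldehyde.

Step 5
Reactants: 7 3-methoxy-4-(TIPSO)benzaldehyde
Product: 8 [3-methoxy-4-(TIPSO)phenyl]methanol
Conditions: NaBH4, MeOH, 0 °C
Reagents that add atoms: none
Why: Borohydride reduction of the aryl aldehyde gives the benzylic alcohol for the etherification; the aryl silyl ether is stable to brief exposure at 0 °C.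

Step 6
Reactants: 5 [5-bromo-2-(TBSO)-3-methoxyphenyl]acetic acid
Product: 10 methyl (5-bromo-2-hydroxy-3-methoxyphenyl)acetate, via phenol acid 9 (not isolated)
Conditions: Bu4NF, THF, 0 °C; then HCl in MeOH (1.25 M), rt
Reagents that add atoms: methanol, CO
Why: Fluoride desilylation of the aryl silyl ether followed by Fischer esterification; in acidic methanol the phenol acid, and any benzofuranone formed from it, should end as the open methyl ester with the phenol free.

Step 7
Reactants: 10 methyl (5-bromo-2-hydroxy-3-methoxyphenyl)acetate; 8 [3-methoxy-4-(TIPSO)phenyl]methanol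
Product: 11 methyl {5-bromo-3-methoxy-2-[(3-methoxy-4-(TIPSO)phenyl)methoxy]phenyl}acetate
Conditions: PPh3, DIAD, THF, 0 °C → rt
Reagents that add atoms: none
Why: Mitsunobu etherification alkylates the phenol (pKa about 10) with the primary benzylic alcohol under neutral conditions, avoiding an ionisation-prone silyloxybenzyl halide and basic media that would attack the aryl silyl ether.

Step 8
Reactants: 11 methyl {5-bromo-3-methoxy-2-[(3-methoxy-4-(TIPSO)phenyl)methoxy]phenyl}acetate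
Product: 12 methyl 2-diazo-2-{5-bromo-3-methoxy-2-[(3-methoxy-4-(TIPSO)phenyl)methoxy]phenyl}acetate
Conditions: 4-acetamidobenzenesulfonyl azide, DBU, MeCN, 0 °C → rt
Reagents that add atoms: 4-acetamidobenzenesulfonyl azide, CC(=O)Nc1ccc(cc1)S(=O)(=O)N=[N+]=[N-]
Why: Regitz diazo transfer: DBU deprotonates the benzylic, ester-activated CH2 and the enolate takes N2 from the sulfonyl azide, the standard entry to aryldiazoacetates.

Step 9
Reactants: 12 methyl 2-diazo-2-{5-bromo-3-methoxy-2-[(3-methoxy-4-(TIPSO)phenyl)methoxy]phenyl}acetate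
Product: 14 methyl (2S,3S)-5-bromo-7-methoxy-2-[3-methoxy-4-(TIPSO)phenyl]-2,3-dihydro-1-benzofuran-3-carboxylate (trans), via cis ester 13 (not isolated)
Conditions: Rh2(R-PTTL)4 (1 mol %), toluene, −60 °C (slow addition of 12); then DBU, −60 °C → 40 °C
Reagents that add atoms: none
Why: Loss of N2 at the divalent rhodium centre gives a donor/acceptor carbenoid whose electrophilic carbon inserts into one of the two enantiotopic C–H bonds of the ArA–CH2–O group through a concerted, asynchronous three-centre (hydride-transfer-like) transition state; the closest known reaction type is the enantioselective intramolecular C–H insertion of 2-(benzyloxy)aryl diazoacetates, 5-bromo members included, with chiral dirhodium carboxylates. The dihydrofuran ring closes by 1,5-insertion, that is C3–C2 bond formation through a five-membered cyclic transition state made of the carbenoid carbon, two ring B carbons, the ether oxygen and the benzylic carbon. C2 is set by the catalyst, whose phthalimido walls distinguish the two benzylic hydrogens, and the kinetic product should be the cis ester 13. C3 is then set thermodynamically: DBU enolises the ester and reprotonation places it trans to the C2 aryl group, while C2 is safe because ring opening of the enolate would be the reverse of a disfavoured 5-endo-trig closure. The step needs site selectivity for the ether C–H bond over attack on the aromatic rings or the methoxy groups, secured by the five-membered geometry, the activation of that bond by the ether oxygen and electron-rich ring A, the selective donor/acceptor carbenoid and the low temperature. The aryl bromide and the TIPS ether are inert and stay as handles.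

Step 10
Reactants: 14 methyl (2S,3S)-5-bromo-7-methoxy-2-[3-methoxy-4-(TIPSO)phenyl]-2,3-dihydro-1-benzofuran-3-carboxylate
Product: 15 {(2S,3R)-5-bromo-7-methoxy-2-[3-methoxy-4-(TIPSO)phenyl]-2,3-dihydro-1-benzofuran-3-yl}methanol
Conditions: LiBH4, MeOH (2 equiv), THF, 0 °C → rt
Reagents that add atoms: none
Why: Ester reduction with LiBH4 gives the CH2OH group and leaves the aryl bromide, the aryl silyl ether and the cyclic benzylic ether alone; C3 is already in its thermodynamic configuration (3S becomes 3R only through the priority rules).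

Step 11
Reactants: 15 {(2S,3R)-5-bromo-7-methoxy-2-[3-methoxy-4-(TIPSO)phenyl]-2,3-dihydro-1-benzofuran-3-yl}methanol
Product: 16 (2S,3R)-5-bromo-3-[(TBSO)methyl]-7-methoxy-2-[3-methoxy-4-(TIPSO)phenyl]-2,3-dihydro-1-benzofuran
Conditions: t-BuMe2SiCl, imidazole, CH2Cl2, rt
Reagents that add atoms: tert-butyldimethylsilyl chloride, CC(C)(C)[Si](C)(C)Cl
Why: Imidazole-promoted silylation of the primary alcohol removes the only acidic hydrogen before the organometallic step.

Step 12
Reactants: 17 dibenzyl malonate; 18 (R)-epichlorohydrin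
Product: 19 benzyl (1R,5R)-2-oxo-3-oxabicyclo[3.1.0]hexane-1-carboxylate
Conditions: NaOCH2Ph (1 M in PhCH2OH), THF, 0 °C → 65 °C
Reagents that add atoms: none
Why: Tandem malonate alkylation, cyclopropanation and lactonisation: the malonate anion opens the epoxide at CH2, the alkoxide recloses to the transposed epoxide with loss of chloride, a 3-exo-tet attack with inversion forms the cyclopropane and the freed alkoxide lactonises on the cis ester, so the (R) centre of 18 becomes C5 (R) and dictates C1 (R); the benzyl ester is chosen so that the later decarboxylation can be run under neutral conditions.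

Step 13
Reactants: 16 (2S,3R)-5-bromo-3-[(TBSO)methyl]-7-methoxy-2-[3-methoxy-4-(TIPSO)phenyl]-2,3-dihydro-1-benzofuran; 19 benzyl (1R,5R)-2-oxo-3-oxabicyclo[3.1.0]hexane-1-carboxylate
Product: 22 benzyl (3R,4R)-4-({(2S,3R)-3-[(TBSO)methyl]-7-methoxy-2-[3-methoxy-4-(TIPSO)phenyl]-2,3-dihydro-1-benzofuran-5-yl}methyl)-2-oxooxolane-3-carboxylate (3,4-trans), via aryllithium 20 (not isolated), via arylmagnesium bromide 21 (not isolated)
Conditions: t-BuLi (2 equiv), THF, −78 °C; MgBr2·OEt2, −78 → −30 °C; CuI (0.2 equiv), 19, −30 → 0 °C; aq. NH4Cl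
Reagents that add atoms: none
Why: Bromine–lithium exchange, transmetalation to magnesium and CuI-catalysed homoconjugate (SN2-type) opening of the doubly activated cyclopropane at its CH2 group, a known reaction of this bicyclic lactone class with aryl Grignard reagents; C4 of the new lactone is the untouched C5 of 19 and the acidic malonate-type C3 settles trans.

Step 14
Reactants: 22 benzyl (3R,4R)-4-({(2S,3R)-3-[(TBSO)methyl]-7-methoxy-2-[3-methoxy-4-(TIPSO)phenyl]-2,3-dihydro-1-benzofuran-5-yl}methyl)-2-oxooxolane-3-carboxylate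
Product: 24 (4R)-4-({(2S,3R)-3-[(TBSO)methyl]-7-methoxy-2-[3-methoxy-4-(TIPSO)phenyl]-2,3-dihydro-1-benzofuran-5-yl}methyl)oxolan-2-one, via carboxylic acid 23 (not isolated)
Conditions: H2 (1 atm), 10% Pd/C, EtOAc, rt (short contact); filtration; toluene, 100 °C
Reagents that add atoms: none
Why: Hydrogenolysis of the benzyl ester and thermal decarboxylation of the malonic-type β-carboxy lactone run under neutral conditions that spare both silyl ethers; the benzyl ester should cleave far faster than the cyclic 2-aryl ether of the dihydrobenzofuran, and the remaining lactone stereocentre (C4) is not enolisable.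

Step 15
Reactants: 5 [5-bromo-2-(TBSO)-3-methoxyphenyl]acetic acid; 25 (S)-4-benzyl-1,3-oxazolidin-2-one
Product: 27 (4S)-4-benzyl-3-{[5-bromo-2-(TBSO)-3-methoxyphenyl]acetyl}-1,3-oxazolidin-2-one, via mixed pivalic anhydride 26 (not isolated)
Conditions: t-BuCOCl, Et3N, THF, −20 °C; then LiCl, 25, −20 °C → rt
Reagents that add atoms: none
Why: N-Acylation of the oxazolidinone through the mixed pivalic anhydride (LiCl/Et3N variant) attaches the chiral auxiliary without strong base.

Step 16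
Reactants: 27 (4S)-4-benzyl-3-{[5-bromo-2-(TBSO)-3-methoxyphenyl]acetyl}-1,3-oxazolidin-2-one; 7 3-methoxy-4-(TIPSO)benzaldehyde
Product: 29 (4S)-4-benzyl-3-{(2R,3S)-2-[5-bromo-2-(TBSO)-3-methoxyphenyl]-3-hydroxy-3-[3-methoxy-4-(TIPSO)phenyl]propanoyl}-1,3-oxazolidin-2-one, via trimethylsilyl ether 28 (not isolated)
Conditions: MgCl2 (0.2 equiv), Et3N, Me3SiCl, EtOAc, rt; then 1 M HCl, THF, 0 °C
Reagents that add atoms: none
Why: Magnesium halide-catalysed direct anti-aldol reaction of an N-acyloxazolidinone with a non-enolisable aromatic aldehyde (silyl trapping turns the catalyst over): the chelated Z-enolate should add through a boat-like transition state on the face away from the auxiliary benzyl group, setting 2R at the ring C-bearing carbon and 3S at the carbinol, the anti pair required.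

Step 17
Reactants: 29 (4S)-4-benzyl-3-{(2R,3S)-2-[5-bromo-2-(TBSO)-3-methoxyphenyl]-3-hydroxy-3-[3-methoxy-4-(TIPSO)phenyl]propanoyl}-1,3-oxazolidin-2-one
Product: 30 (1S,2S)-2-[5-bromo-2-(TBSO)-3-methoxyphenyl]-1-[3-methoxy-4-(TIPSO)phenyl]propane-1,3-diol
Conditions: LiBH4, MeOH (1 equiv), THF, 0 °C
Reagents that add atoms: none
Why: Reductive removal of the auxiliary with LiBH4 (hydride attack at the exocyclic imide carbonyl, assisted by the neighbouring alkoxide) gives the 1,3-diol at a temperature where retro-aldol cleavage should not compete; both centres are untouched (2R becomes 2S only through the priority rules).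

Step 18
Reactants: 30 (1S,2S)-2-[5-bromo-2-(TBSO)-3-methoxyphenyl]-1-[3-methoxy-4-(TIPSO)phenyl]propane-1,3-diol
Product: 31 (4S,5S)-5-[5-bromo-2-(TBSO)-3-methoxyphenyl]-2,2-di-tert-butyl-4-[3-methoxy-4-(TIPSO)phenyl]-1,3,2-dioxasilinane
Conditions: t-Bu2Si(OTf)2, 2,6-lutidine, CH2Cl2, 0 °C
Reagents that add atoms: di-tert-butylsilyl bis(trifluoromethanesulfonate), CC(C)(C)[Si](OS(=O)(=O)C(F)(F)F)(OS(=O)(=O)C(F)(F)F)C(C)(C)C
Why: Cyclic silylene formation from the anti 1,3-diol gives a six-membered ring with both aryl groups equatorial; it protects both hydroxyls in one operation and is removable by fluoride without acid.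

Step 19
Reactants: 31 (4S,5S)-5-[5-bromo-2-(TBSO)-3-methoxyphenyl]-2,2-di-tert-butyl-4-[3-methoxy-4-(TIPSO)phenyl]-1,3,2-dioxasilinane
Product: 34 {4-(TBSO)-3-[(4S,5S)-2,2-di-tert-butyl-4-(3-methoxy-4-(TIPSO)phenyl)-1,3,2-dioxasilinan-5-yl]-5-methoxyphenyl}methanol, via aryllithium 32 (not isolated), via aldehyde 33 (not isolated)
Conditions: n-BuLi, THF, −78 °C; DMF, −78 → −20 °C; AcOH, MeOH, then NaBH4, 0 °C
Reagents that add atoms: N,N-dimethylformamide, CN(C)C=O
Why: Bromine–lithium exchange and formylation of the aryllithium with DMF, then borohydride reduction of the aldehyde in the same flask; buffering with AcOH before NaBH4 keeps the para-formyl aryl silyl ether from alkoxide attack.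

Step 20
Reactants: 34 {4-(TBSO)-3-[(4S,5S)-2,2-di-tert-butyl-4-(3-methoxy-4-(TIPSO)phenyl)-1,3,2-dioxasilinan-5-yl]-5-methoxyphenyl}methanol
Product: 35 (4S,5S)-5-[5-(bromomethyl)-2-(TBSO)-3-methoxyphenyl]-2,2-di-tert-butyl-4-[3-methoxy-4-(TIPSO)phenyl]-1,3,2-dioxasilinane
Conditions: CBr4, PPh3, 2,6-lutidine (cat.), CH2Cl2, 0 °C
Reagents that add atoms: carbon tetrabromide, BrC(Br)(Br)Br
Why: Appel bromination converts the benzylic alcohol into the bromide under neutral conditions that spare the silyl groups; the para-silyloxybenzyl bromide is used at once.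

Step 21
Reactants: 24 (4R)-4-({(2S,3R)-3-[(TBSO)methyl]-7-methoxy-2-[3-methoxy-4-(TIPSO)phenyl]-2,3-dihydro-1-benzofuran-5-yl}methyl)oxolan-2-one; 35 (4S,5S)-5-[5-(bromomethyl)-2-(TBSO)-3-methoxyphenyl]-2,2-di-tert-butyl-4-[3-methoxy-4-(TIPSO)phenyl]-1,3,2-dioxasilinane
Product: 37 fully silylated target (3R,4R)-3-{4-(TBSO)-3-[(4S,5S)-2,2-di-tert-butyl-4-(3-methoxy-4-(TIPSO)phenyl)-1,3,2-dioxasilinan-5-yl]-5-methoxybenzyl}-4-({(2S,3R)-3-[(TBSO)methyl]-7-methoxy-2-[3-methoxy-4-(TIPSO)phenyl]-2,3-dihydro-1-benzofuran-5-yl}methyl)oxolan-2-one, via lithium enolate 36 (not isolated)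
Conditions: LiN(SiMe3)2, THF, −78 °C; then 35, DMPU, −78 → −40 °C
Reagents that add atoms: none
Why: Alkylation of a γ-butyrolactone lithium enolate with a benzylic bromide: the electrophile approaches anti to the C4 substituent, which sets C3 (R) and gives the 3,4-trans lactone, the kinetic and also the thermodynamic outcome for dibenzylbutyrolactones.

Step 22
Reactants: 37 fully silylated target
Product: 38 CNP0186558.2, (3R,4R)-3-{3-[(1S,2S)-1,3-dihydroxy-1-(4-hydroxy-3-methoxyphenyl)propan-2-yl]-4-hydroxy-5-methoxybenzyl}-4-{[(2S,3R)-2-(4-hydroxy-3-methoxyphenyl)-3-(hydroxymethyl)-7-methoxy-2,3-dihydro-1-benzofuran-5-yl]methyl}oxolan-2-one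
Conditions: Bu4NF, AcOH (1:1), THF, 0 °C → rt
Reagents that add atoms: none
Why: Global fluoride desilylation cleaves the two aryl TIPS ethers, the aryl and alkyl TBS ethers and the silylene, and buffering with AcOH should prevent phenoxide-driven quinone methide formation at the ring D carbinol and enolisation of the lactone.

**Compound list**
1 | 5-bromo-2-hydroxy-3-methoxybenzaldehyde | COc1cc(Br)cc(C=O)c1O | starting material
2 | 5-bromo-2-(TBSO)-3-methoxybenzaldehyde | COc1cc(Br)cc(C=O)c1O[Si](C)(C)C(C)(C)C | intermediate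
3 | tert-butyl[4-bromo-2-methoxy-6-(2-methoxyethenyl)phenoxy]dimethylsilane (E/Z mixture, E written) | CO/C=C/c1cc(Br)cc(OC)c1O[Si](C)(C)C(C)(C)C | intermediate
4 | [5-bromo-2-(TBSO)-3-methoxyphenyl]acetaldehyde (not isolated) | O=CCc1cc(Br)cc(OC)c1O[Si](C)(C)C(C)(C)C | intermediate
5 | [5-bromo-2-(TBSO)-3-methoxyphenyl]acetic acid | OC(=O)Cc1cc(Br)cc(OC)c1O[Si](C)(C)C(C)(C)C | intermediate
6 | vanillin | COc1cc(C=O)ccc1O | starting material
7 | 3-methoxy-4-(TIPSO)benzaldehyde | COc1cc(C=O)ccc1O[Si](C(C)C)(C(C)C)C(C)C | intermediate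
8 | [3-methoxy-4-(TIPSO)phenyl]methanol | COc1cc(CO)ccc1O[Si](C(C)C)(C(C)C)C(C)C | intermediate
9 | (5-bromo-2-hydroxy-3-methoxyphenyl)acetic acid (not isolated) | OC(=O)Cc1cc(Br)cc(OC)c1O | intermediate
10 | methyl (5-bromo-2-hydroxy-3-methoxyphenyl)acetate | COC(=O)Cc1cc(Br)cc(OC)c1O | intermediate
11 | methyl {5-bromo-3-methoxy-2-[(3-methoxy-4-(TIPSO)phenyl)methoxy]phenyl}acetate | COC(=O)Cc1cc(Br)cc(OC)c1OCc1ccc(O[Si](C(C)C)(C(C)C)C(C)C)c(OC)c1 | intermediate
12 | methyl 2-diazo-2-{5-bromo-3-methoxy-2-[(3-methoxy-4-(TIPSO)phenyl)methoxy]phenyl}acetate | COC(=O)C(=[N+]=[N-])c1cc(Br)cc(OC)c1OCc1ccc(O[Si](C(C)C)(C(C)C)C(C)C)c(OC)c1 | intermediate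
13 | methyl (2S,3R)-5-bromo-7-methoxy-2-[3-methoxy-4-(TIPSO)phenyl]-2,3-dihydro-1-benzofuran-3-carboxylate (cis, not isolated) | Brc1cc(OC)c2c(c1)[C@@H](C(=O)OC)[C@@H](c1ccc(O[Si](C(C)C)(C(C)C)C(C)C)c(OC)c1)O2 | intermediate
14 | methyl (2S,3S)-5-bromo-7-methoxy-2-[3-methoxy-4-(TIPSO)phenyl]-2,3-dihydro-1-benzofuran-3-carboxylate (trans) | Brc1cc(OC)c2c(c1)[C@H](C(=O)OC)[C@@H](c1ccc(O[Si](C(C)C)(C(C)C)C(C)C)c(OC)c1)O2 | intermediate
15 | {(2S,3R)-5-bromo-7-methoxy-2-[3-methoxy-4-(TIPSO)phenyl]-2,3-dihydro-1-benzofuran-3-yl}methanol | Brc1cc(OC)c2c(c1)[C@H](CO)[C@@H](c1ccc(O[Si](C(C)C)(C(C)C)C(C)C)c(OC)c1)O2 | intermediate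
16 | (2S,3R)-5-bromo-3-[(TBSO)methyl]-7-methoxy-2-[3-methoxy-4-(TIPSO)phenyl]-2,3-dihydro-1-benzofuran | Brc1cc(OC)c2c(c1)[C@H](CO[Si](C)(C)C(C)(C)C)[C@@H](c1ccc(O[Si](C(C)C)(C(C)C)C(C)C)c(OC)c1)O2 | intermediate
17 | dibenzyl malonate | O=C(CC(=O)OCc1ccccc1)OCc1ccccc1 | starting material
18 | (R)-epichlorohydrin | ClC[C@H]1CO1 | starting material
19 | benzyl (1R,5R)-2-oxo-3-oxabicyclo[3.1.0]hexane-1-carboxylate | O=C(OCc1ccccc1)[C@]12C[C@H]1COC2=O | intermediate
20 | 5-lithio derivative of 16 (not isolated) | [Li]c1cc(OC)c2c(c1)[C@H](CO[Si](C)(C)C(C)(C)C)[C@@H](c1ccc(O[Si](C(C)C)(C(C)C)C(C)C)c(OC)c1)O2 | intermediate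
21 | 5-(bromomagnesio) derivative of 16 (not isolated) | Br[Mg]c1cc(OC)c2c(c1)[C@H](CO[Si](C)(C)C(C)(C)C)[C@@H](c1ccc(O[Si](C(C)C)(C(C)C)C(C)C)c(OC)c1)O2 | intermediate
22 | benzyl (3R,4R)-4-({(2S,3R)-3-[(TBSO)methyl]-7-methoxy-2-[3-methoxy-4-(TIPSO)phenyl]-2,3-dihydro-1-benzofuran-5-yl}methyl)-2-oxooxolane-3-carboxylate (3,4-trans, C3 labile) | O=C(OCc1ccccc1)[C@H]1C(=O)OC[C@@H]1Cc1cc(OC)c2c(c1)[C@H](CO[Si](C)(C)C(C)(C)C)[C@@H](c1ccc(O[Si](C(C)C)(C(C)C)C(C)C)c(OC)c1)O2 | intermediate
23 | (3S,4R)-4-({(2S,3R)-3-[(TBSO)methyl]-7-methoxy-2-[3-methoxy-4-(TIPSO)phenyl]-2,3-dihydro-1-benzofuran-5-yl}methyl)-2-oxooxolane-3-carboxylic acid (not isolated) | OC(=O)[C@H]1C(=O)OC[C@@H]1Cc1cc(OC)c2c(c1)[C@H](CO[Si](C)(C)C(C)(C)C)[C@@H](c1ccc(O[Si](C(C)C)(C(C)C)C(C)C)c(OC)c1)O2 | intermediate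
24 | (4R)-4-({(2S,3R)-3-[(TBSO)methyl]-7-methoxy-2-[3-methoxy-4-(TIPSO)phenyl]-2,3-dihydro-1-benzofuran-5-yl}methyl)oxolan-2-one | C1C(=O)OC[C@@H]1Cc1cc(OC)c2c(c1)[C@H](CO[Si](C)(C)C(C)(C)C)[C@@H](c1ccc(O[Si](C(C)C)(C(C)C)C(C)C)c(OC)c1)O2 | intermediate
25 | (S)-4-benzyl-1,3-oxazolidin-2-one | O=C1N[C@@H](Cc2ccccc2)CO1 | starting material
26 | [5-bromo-2-(TBSO)-3-methoxyphenyl]acetic pivalic anhydride (not isolated) | CC(C)(C)C(=O)OC(=O)Cc1cc(Br)cc(OC)c1O[Si](C)(C)C(C)(C)C | intermediate
27 | (4S)-4-benzyl-3-{[5-bromo-2-(TBSO)-3-methoxyphenyl]acetyl}-1,3-oxazolidin-2-one | O=C1OC[C@H](Cc2ccccc2)N1C(=O)Cc1cc(Br)cc(OC)c1O[Si](C)(C)C(C)(C)C | intermediate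
28 | O-trimethylsilyl ether of 29, (2R,3S) (not isolated) | COc1cc([C@@H](O[Si](C)(C)C)[C@H](C(=O)N2[C@@H](Cc3ccccc3)COC2=O)c2cc(Br)cc(OC)c2O[Si](C)(C)C(C)(C)C)ccc1O[Si](C(C)C)(C(C)C)C(C)C | intermediate
29 | (4S)-4-benzyl-3-{(2R,3S)-2-[5-bromo-2-(TBSO)-3-methoxyphenyl]-3-hydroxy-3-[3-methoxy-4-(TIPSO)phenyl]propanoyl}-1,3-oxazolidin-2-one | COc1cc([C@@H](O)[C@H](C(=O)N2[C@@H](Cc3ccccc3)COC2=O)c2cc(Br)cc(OC)c2O[Si](C)(C)C(C)(C)C)ccc1O[Si](C(C)C)(C(C)C)C(C)C | intermediate
30 | (1S,2S)-2-[5-bromo-2-(TBSO)-3-methoxyphenyl]-1-[3-methoxy-4-(TIPSO)phenyl]propane-1,3-diol | COc1cc([C@@H](O)[C@H](CO)c2cc(Br)cc(OC)c2O[Si](C)(C)C(C)(C)C)ccc1O[Si](C(C)C)(C(C)C)C(C)C | intermediate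
31 | (4S,5S)-5-[5-bromo-2-(TBSO)-3-methoxyphenyl]-2,2-di-tert-butyl-4-[3-methoxy-4-(TIPSO)phenyl]-1,3,2-dioxasilinane | COc1cc([C@H]2O[Si](C(C)(C)C)(C(C)(C)C)OC[C@@H]2c2cc(Br)cc(OC)c2O[Si](C)(C)C(C)(C)C)ccc1O[Si](C(C)C)(C(C)C)C(C)C | intermediate
32 | aryllithium from 31 (Li in place of Br, not isolated) | COc1cc([C@H]2O[Si](C(C)(C)C)(C(C)(C)C)OC[C@@H]2c2cc([Li])cc(OC)c2O[Si](C)(C)C(C)(C)C)ccc1O[Si](C(C)C)(C(C)C)C(C)C | intermediate
33 | 4-(TBSO)-3-[(4S,5S)-2,2-di-tert-butyl-4-(3-methoxy-4-(TIPSO)phenyl)-1,3,2-dioxasilinan-5-yl]-5-methoxybenzaldehyde (not isolated) | COc1cc([C@H]2O[Si](C(C)(C)C)(C(C)(C)C)OC[C@@H]2c2cc(C=O)cc(OC)c2O[Si](C)(C)C(C)(C)C)ccc1O[Si](C(C)C)(C(C)C)C(C)C | intermediate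
34 | {4-(TBSO)-3-[(4S,5S)-2,2-di-tert-butyl-4-(3-methoxy-4-(TIPSO)phenyl)-1,3,2-dioxasilinan-5-yl]-5-methoxyphenyl}methanol | COc1cc([C@H]2O[Si](C(C)(C)C)(C(C)(C)C)OC[C@@H]2c2cc(CO)cc(OC)c2O[Si](C)(C)C(C)(C)C)ccc1O[Si](C(C)C)(C(C)C)C(C)C | intermediate
35 | (4S,5S)-5-[5-(bromomethyl)-2-(TBSO)-3-methoxyphenyl]-2,2-di-tert-butyl-4-[3-methoxy-4-(TIPSO)phenyl]-1,3,2-dioxasilinane | COc1cc([C@H]2O[Si](C(C)(C)C)(C(C)(C)C)OC[C@@H]2c2cc(CBr)cc(OC)c2O[Si](C)(C)C(C)(C)C)ccc1O[Si](C(C)C)(C(C)C)C(C)C | intermediate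
36 | lithium enolate of 24 (not isolated) | C1=C(O[Li])OC[C@@H]1Cc1cc(OC)c2c(c1)[C@H](CO[Si](C)(C)C(C)(C)C)[C@@H](c1ccc(O[Si](C(C)C)(C(C)C)C(C)C)c(OC)c1)O2 | intermediate
37 | fully silylated target, (3R,4R)-lactone with (4S,5S)-dioxasilinane and (2S,3R)-dihydrobenzofuran | COc1cc([C@H]2O[Si](C(C)(C)C)(C(C)(C)C)OC[C@@H]2c2cc(C[C@H]3C(=O)OC[C@@H]3Cc3cc(OC)c4c(c3)[C@H](CO[Si](C)(C)C(C)(C)C)[C@@H](c3ccc(O[Si](C(C)C)(C(C)C)C(C)C)c(OC)c3)O4)cc(OC)c2O[Si](C)(C)C(C)(C)C)ccc1O[Si](C(C)C)(C(C)C)C(C)C | intermediate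
38 | CNP0186558.2 | COc1cc([C@@H](O)[C@H](CO)c2cc(C[C@H]3C(=O)OC[C@@H]3Cc3cc(OC)c4c(c3)[C@H](CO)[C@@H](c3ccc(O)c(OC)c3)O4)cc(OC)c2O)ccc1O | target

**Step count and risks**
Total: 22 steps. Longest linear sequence: 13 steps (1, 2, 3, 6, 7, 8, 9, 10, 11, 13, 14, 21, 22); the ring C–D branch (1, 2, 3, 15–20) joins at step 21.

Step 9 may suffer from poor discrimination between the two benzylic hydrogens, or from the wrong sense, because the 7-methoxy group and the very electron-rich ring A can push the insertion towards a stepwise hydride-transfer pathway that the catalyst controls less well. The fallback gives up catalyst control for resolution. It sets out from 12: insertion with achiral Rh2(OAc)4 in CH2Cl2 followed by DBU should give the racemic trans ester F1, and LiBH4 reduction the racemic alcohol F2. Esterification with (S)-2-methoxy-2-phenylacetic acid (DCC, DMAP) gives the (S)-O-methylmandelate of the (2S,3R)-alcohol F3 and the (S)-O-methylmandelate of the (2R,3S)-alcohol F4, which are separated by chromatography. LiBH4 cleavage of F3 comes back to the route at 15.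

Step 16 may stall or lose anti selectivity, since the enolate carries a hindered ortho-silyloxyaryl group, the aldehyde is deactivated by its para oxygen, and a reversible aldol would erode the kinetic ratio. The fallback builds the same two centres by allylboration. It sets out from 2: Wittig methylenation (Ph3PCH3Br, KOt-Bu) gives 5-bromo-2-(TBSO)-3-methoxystyrene F5, and cross-metathesis with allylboronic acid pinacol ester (second-generation Grubbs catalyst) gives the (E)-3-arylallyl pinacol boronate F6. Allylboration of 7 through a chair transition state, catalysed by the chiral phosphoric acid (S)-TRIP (antipode assigned by analogy with simple allyl and crotyl boronates), gives the anti homoallylic alcohol F7. Ozonolysis with NaBH4 work-up comes back to the route at 30.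

Step 13 may fail through addition of the aryl-metal species to the lactone or ester carbonyl, or through its protonation or homocoupling, before the homoconjugate opening takes place. The fallback joins the aryl group to a four-carbon lactone precursor by cross-coupling. It sets out from 16: Miyaura borylation (B2pin2, Pd(dppf)Cl2, KOAc, dioxane, 80 °C) gives the aryl pinacol boronate F8. Suzuki–Miyaura coupling with 4-(bromomethyl)furan-2(5H)-one (Pd(PPh3)4, K3PO4, dioxane, 60 °C) gives the 4-(arylmethyl)butenolide F9. CuH-catalysed asymmetric conjugate reduction (Cu(OAc)2, the p-tol-BINAP antipode that gives the (R)-lactone, polymethylhydrosiloxane, t-BuOH, toluene) comes back to the route at 24, so steps 12 and 14 are not needed.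

Further compounds
F1 | step 9 | racemic methyl trans-5-bromo-7-methoxy-2-[3-methoxy-4-(TIPSO)phenyl]-2,3-dihydro-1-benzofuran-3-carboxylate (both enantiomers written) | Brc1cc(OC)c2c(c1)[C@H](C(=O)OC)[C@@H](c1ccc(O[Si](C(C)C)(C(C)C)C(C)C)c(OC)c1)O2.Brc1cc(OC)c2c(c1)[C@@H](C(=O)OC)[C@H](c1ccc(O[Si](C(C)C)(C(C)C)C(C)C)c(OC)c1)O2
F2 | step 9 | racemic trans-{5-bromo-7-methoxy-2-[3-methoxy-4-(TIPSO)phenyl]-2,3-dihydro-1-benzofuran-3-yl}methanol (both enantiomers written) | Brc1cc(OC)c2c(c1)[C@H](CO)[C@@H](c1ccc(O[Si](C(C)C)(C(C)C)C(C)C)c(OC)c1)O2.Brc1cc(OC)c2c(c1)[C@@H](CO)[C@H](c1ccc(O[Si](C(C)C)(C(C)C)C(C)C)c(OC)c1)O2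
F3 | step 9 | {(2S,3R)-5-bromo-7-methoxy-2-[3-methoxy-4-(TIPSO)phenyl]-2,3-dihydro-1-benzofuran-3-yl}methyl (S)-2-methoxy-2-phenylacetate | Brc1cc(OC)c2c(c1)[C@H](COC(=O)[C@@H](OC)c1ccccc1)[C@@H](c1ccc(O[Si](C(C)C)(C(C)C)C(C)C)c(OC)c1)O2
F4 | step 9 | {(2R,3S)-5-bromo-7-methoxy-2-[3-methoxy-4-(TIPSO)phenyl]-2,3-dihydro-1-benzofuran-3-yl}methyl (S)-2-methoxy-2-phenylacetate | Brc1cc(OC)c2c(c1)[C@@H](COC(=O)[C@@H](OC)c1ccccc1)[C@H](c1ccc(O[Si](C(C)C)(C(C)C)C(C)C)c(OC)c1)O2
F5 | step 16 | 5-bromo-2-(TBSO)-3-methoxystyrene | C=Cc1cc(Br)cc(OC)c1O[Si](C)(C)C(C)(C)C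
F6 | step 16 | 2-{(E)-3-[5-bromo-2-(TBSO)-3-methoxyphenyl]prop-2-en-1-yl}-4,4,5,5-tetramethyl-1,3,2-dioxaborolane | CC1(C)OB(C/C=C/c2cc(Br)cc(OC)c2O[Si](C)(C)C(C)(C)C)OC1(C)C
F7 | step 16 | (1S,2R)-2-[5-bromo-2-(TBSO)-3-methoxyphenyl]-1-[3-methoxy-4-(TIPSO)phenyl]but-3-en-1-ol (anti) | COc1cc([C@@H](O)[C@H](C=C)c2cc(Br)cc(OC)c2O[Si](C)(C)C(C)(C)C)ccc1O[Si](C(C)C)(C(C)C)C(C)C
F8 | step 13 | 2-{(2S,3R)-3-[(TBSO)methyl]-7-methoxy-2-[3-methoxy-4-(TIPSO)phenyl]-2,3-dihydro-1-benzofuran-5-yl}-4,4,5,5-tetramethyl-1,3,2-dioxaborolane | CC1(C)OB(OC1(C)C)c1cc(OC)c2c(c1)[C@H](CO[Si](C)(C)C(C)(C)C)[C@@H](c1ccc(O[Si](C(C)C)(C(C)C)C(C)C)c(OC)c1)O2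
F9 | step 13 | 4-({(2S,3R)-3-[(TBSO)methyl]-7-methoxy-2-[3-methoxy-4-(TIPSO)phenyl]-2,3-dihydro-1-benzofuran-5-yl}methyl)furan-2(5H)-one | O=C1OCC(Cc2cc(OC)c3c(c2)[C@H](CO[Si](C)(C)C(C)(C)C)[C@@H](c2ccc(O[Si](C(C)C)(C(C)C)C(C)C)c(OC)c2)O3)=C1
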